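**Plan**

1. Retrosynthesis: both C–Br bonds are cut first (each back to an alcohol, SN2 inversion; C1'–Br last, C5–Br before it). The side-chain chlorohydrin is traced to an acetyl group and the C1 acetate to a ring ketone, which leaves (5R)-2-acetyl-5-hydroxy-4,4-dimethylcyclohex-2-en-1-one. Its C2=C3 double bond and C5–C6 single bond are then cut together.
2. Enabling feature: ring carbon C1 (oxygen-bearing) has the C2=C3 alkene α,β to it and both C5 and side-chain carbon C1' β to it, and C4 between C3 and C5 is quaternary. The ring is therefore pentane-2,4-dione (C6–C1–C2–C1'–C2') condensed through both of its nucleophilic carbons with the non-enolisable 2,2-dimethylpropanedial (C3–C4–C5).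
3. Forward: the only ring and the whole C10 skeleton arise in one flask by an enantioselective vinylogous Mukaiyama aldol (C5–C6) followed by intramolecular Knoevenagel condensation (C2=C3). Six functional-group steps follow.
4. Stereochemistry: C5 comes from the chiral titanium–BINOL catalyst. C1 is relayed from C5 by hydroxyl-directed reduction (trans diol). C1' comes from CBS reduction (reagent control). Both bromides are made by SN2 inversion, which turns the trans C1/C5 pattern into the cis acetoxy bromide and the (1'S)-alcohol into the (1'R)-bromide.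

Key step: step 3

Remark: ring numbering is that of the target acetate (C1 OAc, C2 side chain, C3 =CH, C4 CMe2, C5 CHBr, C6 CH2); C1' is the side-chain carbon on C2 and C2' the CH2Cl carbon.
Remark: commercial silyl enol ether 3 is taken as an E/Z mixture; the geometry of this enol ether double bond (in 3, 4, 5 and F2) has no bearing on the route and is left unspecified.

**Step 1**
Reactants: 1 2,2-dimethylpropane-1,3-diol
Product: 2 2,2-dimethylpropanedial
Conditions: (COCl)2, DMSO, CH2Cl2, −78 °C; then Et3N, −78 to 0 °C; used as a solution (volatile)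
Reagents that add atoms: none
Why: Swern oxidation takes both primary alcohols to aldehydes without over-oxidation, and the product cannot enolise because its α-carbon is quaternary.

**Step 2**
Reactants: 3 4-(trimethylsilyloxy)pent-3-en-2-one
Product: 4 2,4-bis(trimethylsilyloxy)penta-1,3-diene
Conditions: LiN(iPr)2 (commercial solution), THF, −78 °C; Me3SiCl, −78 °C to rt
Reagents that add atoms: chlorotrimethylsilane, C[Si](C)(C)Cl
Why: Kinetic deprotonation of the methyl ketone and O-silylation is the standard preparation of 1,3-bis(silyloxy)dienes from 1,3-diketone mono-silyl enol ethers.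

**Step 3**
Reactants: 2 2,2-dimethylpropanedial; 4 2,4-bis(trimethylsilyloxy)penta-1,3-diene
Product: 7 (5R)-2-acetyl-5-hydroxy-4,4-dimethylcyclohex-2-en-1-one, via bis-silylated aldol adduct 5 (not isolated), via hydroxy diketo aldehyde 6 (not isolated)
Conditions: Ti(OiPr)4 (10 mol %), (R)-1,1'-bi-2-naphthol (10 mol %), 4 Å molecular sieves, THF, −78 to −20 °C, 2 in excess (3 equiv); then MeOH, piperidinium acetate (cat.), 0 °C to rt
Reagents that add atoms: none
Why: The titanium–BINOL complex activates one formyl group of 2 and the terminal carbon of dienol ether 4 adds to it in an open Mukaiyama-type transition state (forming C5–C6), silyl transfer to the aldolate oxygen releasing 5 and turning the catalyst over; methanol then unmasks 1,3-diketone 6, whose doubly activated central carbon adds to the second formyl group under amine-salt catalysis and loses water (forming C2=C3). The closest known reaction types are the catalytic enantioselective vinylogous Mukaiyama aldol of 1,3-bis(silyloxy)dienes with aldehydes and the Chan–Brownbridge formal [3+3] cyclocondensation of such dienes with 1,3-dielectrophiles, completed here by a classical intramolecular Knoevenagel condensation. The cyclohexenone ring closes in the 6-(enolendo)-exo-trig mode. The single new stereocenter C5 is set by the catalyst through enantioface selection at the bound aldehyde; (R)-BINOL is proposed to give the (5R)-carbinol on the usual model for this catalyst class (the substituent ranking matches that of aryl aldehydes), the antipodal ligand being used should the opposite sense be found. The step needs mono- over bis-addition (secured by the excess of the inexpensive, volatile dialdehyde), carbon- over oxygen-cyclisation of 6 (the central diketone carbon is the only nucleophile that reaches the formyl carbon through a six-membered transition state, and the absence of strong acid avoids dihydropyranone formation from the δ-hydroxy diketone) and a single dehydration (the hydrogen lost at C2 lies between two carbonyls, whereas quaternary C4 rules out dienol formation and aromatisation and the C5 hydroxyl should survive the mild amine-salt conditions).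

**Step 4**
Reactants: 7 (5R)-2-acetyl-5-hydroxy-4,4-dimethylcyclohex-2-en-1-one
Product: 8 1-[(4R,6R)-4,6-dihydroxy-3,3-dimethylcyclohex-1-en-1-yl]ethan-1-one
Conditions: Me4NBH(OAc)3 (limited excess), MeCN/AcOH, −30 °C
Reagents that add atoms: none
Why: In this hydroxyl-directed (Evans–Saksena) reduction the borohydride exchanges onto the C5 oxygen and delivers hydride to the C1 carbonyl on the same face, so the new C1 hydroxyl should be trans to the C5 hydroxyl (1R), while the acetyl carbonyl is out of reach and is not reduced intermolecularly by this reagent at low temperature.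

**Step 5**
Reactants: 8 1-[(4R,6R)-4,6-dihydroxy-3,3-dimethylcyclohex-1-en-1-yl]ethan-1-one
Product: 9 (1R,5R)-2-acetyl-5-hydroxy-4,4-dimethylcyclohex-2-en-1-yl acetate
Conditions: Ac2O (1.1 equiv), pyridine, CH2Cl2, −20 to 0 °C
Reagents that add atoms: acetic anhydride, CC(=O)OC(C)=O
Why: Site-selective acylation should take the allylic C1 hydroxyl only, because the C5 hydroxyl is neopentylic (next to quaternary C4) and no acyl-transfer catalyst is used.

**Step 6**
Reactants: 9 (1R,5R)-2-acetyl-5-hydroxy-4,4-dimethylcyclohex-2-en-1-yl acetate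
Product: 10 (1R,5S)-2-acetyl-5-bromo-4,4-dimethylcyclohex-2-en-1-yl acetate
Conditions: CBr4, P(n-C8H17)3, toluene, 70 °C
Reagents that add atoms: carbon tetrabromide, BrC(Br)(Br)Br
Why: In this Appel reaction bromide displaces the C5 alkoxyphosphonium ion with inversion (SN2) to give the (5S)-bromide cis to the acetate, and ionisation with Wagner–Meerwein shift or homoallyl participation is disfavoured because the neighbouring alkene is an electron-poor enone.

**Step 7**
Reactants: 10 (1R,5S)-2-acetyl-5-bromo-4,4-dimethylcyclohex-2-en-1-yl acetate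
Product: 12 (1R,5S)-5-bromo-2-(chloroacetyl)-4,4-dimethylcyclohex-2-en-1-yl acetate, via silyl dienol ether 11 (not isolated)
Conditions: Me3SiOTf, Et3N, CH2Cl2, 0 °C; then N-chlorosuccinimide, THF, 0 °C; aqueous NaHCO3 work-up
Reagents that add atoms: N-chlorosuccinimide, O=C1CCC(=O)N1Cl
Why: Soft enolisation can only occur at the acetyl methyl (the other α-carbon is sp2 ring carbon C2), and the resulting cross-conjugated silyl dienol ether 11 should be chlorinated at its terminal carbon (α-halogenation of a silyl enol ether).

**Step 8**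
Reactants: 12 (1R,5S)-5-bromo-2-(chloroacetyl)-4,4-dimethylcyclohex-2-en-1-yl acetate
Product: 13 (1R,5S)-5-bromo-2-[(1S)-2-chloro-1-hydroxyethyl]-4,4-dimethylcyclohex-2-en-1-yl acetate
Conditions: (S)-2-methyl-CBS-oxazaborolidine [(3aS)-1-methyl-3,3-diphenyltetrahydro-1H,3H-pyrrolo[1,2-c][1,3,2]oxazaborole] (20 mol %), BH3·SMe2, THF, −20 °C; MeOH quench
Reagents that add atoms: none
Why: In this Corey–Bakshi–Shibata reduction the ketone binds with the cyclohexenyl group as the large and CH2Cl as the small substituent, so the (S)-catalyst should give the (1'S)-chlorohydrin under reagent control, as with aryl chloromethyl ketones.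

**Step 9**
Reactants: 13 (1R,5S)-5-bromo-2-[(1S)-2-chloro-1-hydroxyethyl]-4,4-dimethylcyclohex-2-en-1-yl acetate
Product: 14 (1R,5S)-5-bromo-2-[(1R)-1-bromo-2-chloroethyl]-4,4-dimethylcyclohex-2-en-1-yl acetate
Conditions: CBr4, PPh3, CH2Cl2, −20 to 0 °C
Reagents that add atoms: carbon tetrabromide, BrC(Br)(Br)Br
Why: This Appel reaction on the allylic alcohol should give the (1'R)-bromide by SN2 inversion, the SN2' path being blocked because the far alkene carbon C3 is neopentylic and the low temperature limiting ion-pair scrambling.

**Compound list**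

1 | 2,2-dimethylpropane-1,3-diol | OCC(C)(C)CO | starting material
2 | 2,2-dimethylpropanedial | O=CC(C)(C)C=O | intermediate
3 | 4-(trimethylsilyloxy)pent-3-en-2-one | CC(=O)C=C(C)O[Si](C)(C)C | starting material
4 | 2,4-bis(trimethylsilyloxy)penta-1,3-diene | C=C(O[Si](C)(C)C)C=C(C)O[Si](C)(C)C | intermediate
5 | (3R)-2,2-dimethyl-5-oxo-3,7-bis(trimethylsilyloxy)oct-6-enal | O=CC(C)(C)[C@H](O[Si](C)(C)C)CC(=O)C=C(C)O[Si](C)(C)C | intermediate
6 | (3R)-3-hydroxy-2,2-dimethyl-5,7-dioxooctanal | O=CC(C)(C)[C@H](O)CC(=O)CC(C)=O | intermediate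
7 | (5R)-2-acetyl-5-hydroxy-4,4-dimethylcyclohex-2-en-1-one | O=C1C[C@@H](O)C(C)(C)C=C1C(C)=O | intermediate
8 | 1-[(4R,6R)-4,6-dihydroxy-3,3-dimethylcyclohex-1-en-1-yl]ethan-1-one | O[C@@H]1C[C@@H](O)C(C)(C)C=C1C(C)=O | intermediate
9 | (1R,5R)-2-acetyl-5-hydroxy-4,4-dimethylcyclohex-2-en-1-yl acetate | CC(=O)O[C@@H]1C[C@@H](O)C(C)(C)C=C1C(C)=O | intermediate
10 | (1R,5S)-2-acetyl-5-bromo-4,4-dimethylcyclohex-2-en-1-yl acetate | CC(=O)O[C@@H]1C[C@H](Br)C(C)(C)C=C1C(C)=O | intermediate
11 | (1R,5S)-5-bromo-4,4-dimethyl-2-[1-(trimethylsilyloxy)ethenyl]cyclohex-2-en-1-yl acetate | CC(=O)O[C@@H]1C[C@H](Br)C(C)(C)C=C1C(=C)O[Si](C)(C)C | intermediate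
12 | (1R,5S)-5-bromo-2-(chloroacetyl)-4,4-dimethylcyclohex-2-en-1-yl acetate | CC(=O)O[C@@H]1C[C@H](Br)C(C)(C)C=C1C(=O)CCl | intermediate
13 | (1R,5S)-5-bromo-2-[(1S)-2-chloro-1-hydroxyethyl]-4,4-dimethylcyclohex-2-en-1-yl acetate | CC(=O)O[C@@H]1C[C@H](Br)C(C)(C)C=C1[C@H](O)CCl | intermediate
14 | (1R,5S)-5-bromo-2-[(1R)-1-bromo-2-chloroethyl]-4,4-dimethylcyclohex-2-en-1-yl acetate | CC(=O)O[C@@H]1C[C@H](Br)C(C)(C)C=C1[C@@H](Br)CCl | target

**Step count and risks**

Total step count: 9. Longest linear sequence: 8 steps (1 → 2 → 7 → 8 → 9 → 10 → 12 → 13 → 14).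

Step 3 is the riskiest. The chelating 1,3-dialdehyde or the product may sequester the titanium catalyst, with loss of turnover and of enantioface selection. Diene 4 may add to both formyl groups. Intermediate 6 may be diverted into oxygen-cyclisation instead of the Knoevenagel closure. The fallback sets out from 2 and 4 and builds the ring in two isolated stages. Dialdehyde 2 is mono-protected (HC(OMe)3, MeOH, cat. p-TsOH, one equivalent) as 3,3-dimethoxy-2,2-dimethylpropanal F1. The same titanium–BINOL-catalysed vinylogous aldol with 4 then meets a single non-chelating formyl group and gives (6R)-8,8-dimethoxy-7,7-dimethyl-2,6-bis(trimethylsilyloxy)oct-2-en-4-one F2. Desilylation on work-up (citric acid, MeOH) gives isolable (6R)-6-hydroxy-8,8-dimethoxy-7,7-dimethyloctane-2,4-dione F3. Mild acetal hydrolysis (LiBF4, wet MeCN) liberates 6, and ethylenediammonium diacetate closes the ring, so the fallback comes back to the route at 7.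

Step 6 is the second risk. SN2 displacement at the neopentylic C5 carbinol may be slow enough for E2 elimination to compete. The C1 acetate may participate through a six-membered acetoxonium ion, giving retention or acyl shift. The phosphine/CBr4 reagent may attack the ketone. The fallback sets out from diol 8 and removes the participating group. The C1 hydroxyl is silylated selectively (Et3SiCl, imidazole, CH2Cl2, −40 °C) to 1-[(4R,6R)-4-hydroxy-3,3-dimethyl-6-(triethylsilyloxy)cyclohex-1-en-1-yl]ethan-1-one F4. The C5 hydroxyl is converted (ClCH2SO2Cl, pyridine, 0 °C) to (1R,5R)-4-acetyl-2,2-dimethyl-5-(triethylsilyloxy)cyclohex-3-en-1-yl chloromethanesulfonate F5. LiBr in DMF at 40–50 °C displaces it with inversion to 1-[(4S,6R)-4-bromo-3,3-dimethyl-6-(triethylsilyloxy)cyclohex-1-en-1-yl]ethan-1-one F6. HF·pyridine (THF, 0 °C) gives 1-[(4S,6R)-4-bromo-6-hydroxy-3,3-dimethylcyclohex-1-en-1-yl]ethan-1-one F7, and acetylation (Ac2O, pyridine) comes back to the route at 10.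

Step 9 is the third risk. Configurational purity at allylic C1' may be lost through ion-pair return, through participation of the C1 acetate, or through bromide exchange on the product. The fallback sets out from 13 and separates activation from displacement. The hydroxyl is converted at −40 °C (MsCl, Et3N, CH2Cl2) to (1R,5S)-5-bromo-2-[(1S)-2-chloro-1-(methanesulfonyloxy)ethyl]-4,4-dimethylcyclohex-2-en-1-yl acetate F8. Without isolation this is displaced by LiBr in acetone at −20 to 0 °C (SN2, inversion), so the fallback comes back to the route at 14.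

**Further compounds**

F1 | step 3 | 3,3-dimethoxy-2,2-dimethylpropanal | COC(OC)C(C)(C)C=O
F2 | step 3 | (6R)-8,8-dimethoxy-7,7-dimethyl-2,6-bis(trimethylsilyloxy)oct-2-en-4-one | CC(O[Si](C)(C)C)=CC(=O)C[C@@H](O[Si](C)(C)C)C(C)(C)C(OC)OC
F3 | step 3 | (6R)-6-hydroxy-8,8-dimethoxy-7,7-dimethyloctane-2,4-dione | CC(=O)CC(=O)C[C@@H](O)C(C)(C)C(OC)OC
F4 | step 6 | 1-[(4R,6R)-4-hydroxy-3,3-dimethyl-6-(triethylsilyloxy)cyclohex-1-en-1-yl]ethan-1-one | CC[Si](CC)(CC)O[C@@H]1C[C@@H](O)C(C)(C)C=C1C(C)=O
F5 | step 6 | (1R,5R)-4-acetyl-2,2-dimethyl-5-(triethylsilyloxy)cyclohex-3-en-1-yl chloromethanesulfonate | CC[Si](CC)(CC)O[C@@H]1C[C@@H](OS(=O)(=O)CCl)C(C)(C)C=C1C(C)=O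
F6 | step 6 | 1-[(4S,6R)-4-bromo-3,3-dimethyl-6-(triethylsilyloxy)cyclohex-1-en-1-yl]ethan-1-one | CC[Si](CC)(CC)O[C@@H]1C[C@H](Br)C(C)(C)C=C1C(C)=O
F7 | step 6 | 1-[(4S,6R)-4-bromo-6-hydroxy-3,3-dimethylcyclohex-1-en-1-yl]ethan-1-one | O[C@@H]1C[C@H](Br)C(C)(C)C=C1C(C)=O
F8 | step 9 | (1R,5S)-5-bromo-2-[(1S)-2-chloro-1-(methanesulfonyloxy)ethyl]-4,4-dimethylcyclohex-2-en-1-yl acetate | CC(=O)O[C@@H]1C[C@H](Br)C(C)(C)C=C1[C@H](OS(C)(=O)=O)CCl
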